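## Retrosynthetic overview

1. C40 target ⇒ C10 trienedial + two diastereomeric C15 phosphonium salts, joined by two successive Wittig olefinations (C11=C12, then C11'=C12').
2. Each salt ⇒ a ring β-hydroxy ketone carrying a tertiary vinyl carbinol side chain (PPh3·HBr, allylic transposition).
3. Key bond C5–O: both β-hydroxy ketones ⇒ one racemic 3-oxo enone by catalyst-controlled conjugate oxygenation (aminocatalytic epoxidation, then Cα–O reduction). The two pseudo-enantiomeric catalysts give the 5S,6S end (OH anti to the chain) and the 5R,6S end (OH syn).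
4. Enone ⇒ α-ionone by vinyl Grignard addition and allylic C–H oxidation at C3.
5. Rings: no carbocycle is built; both six-membered rings come intact from α-ionone. The only ring formed is the transient oxirane of step 3 or 4, opened again in the same step.

Assumption: positions use carotenoid numbering (C1 = CMe2, C3 = C=O, C5 = C(OH)Me, C6 = ring CH bearing the chain), and the quinidine-derived catalyst is taken to oxygenate the C5 face that becomes 5S (quinine-derived: 5R); if the sense is the reverse, the two catalysts are exchanged between steps 3 and 4.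

## Route

Step 1
Reactants: 1 (±)-α-ionone; 2 vinylmagnesium bromide
Product: 3 vinyl-α-ionol, (1E,3RS)-3-methyl-1-[(1RS)-2,6,6-trimethylcyclohex-2-en-1-yl]penta-1,4-dien-3-ol
Conditions: THF, 0 °C, 1 h; aqueous work-up
Reagents that add atoms: none
Why: Grignard 1,2-addition of the hard vinyl nucleophile to the enone carbonyl adds C10–C11 and creates the tertiary bis-allylic carbinol needed for step 5/6; the new carbinol centre forms unselectively and is destroyed later.

Step 2
Reactants: 3 vinyl-α-ionol
Product: 4 racemic enone, (4RS)-4-[(1E,3RS)-3-hydroxy-3-methylpenta-1,4-dien-1-yl]-3,5,5-trimethylcyclohex-2-en-1-one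
Conditions: Rh2(cap)4 (dirhodium tetrakis(caprolactamate), 1 mol %), t-BuOOH (70% in water, 5 equiv), K2CO3 (0.5 equiv), CH2Cl2, 25 °C
Reagents that add atoms: tert-butyl hydroperoxide, CC(C)(C)OO
Why: Radical allylic C–H oxidation (tert-butylperoxyl chain) attacks the only unhindered secondary allylic CH2 (C3) and gives the conjugated enone, while the tertiary alcohol has no carbinol hydrogen and cannot be oxidised.

Step 3
Reactants: 4 racemic enone
Product: 6 anti-hydroxy ketone, (3S,4S)-3-hydroxy-4-[(1E,3RS)-3-hydroxy-3-methylpenta-1,4-dien-1-yl]-3,5,5-trimethylcyclohexan-1-one (carotenoid 5S,6S; ring OH anti to the side chain), via anti-epoxy ketone 5 (not isolated)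
Conditions: 9-amino(9-deoxy)epi-quinidine·2CF3CO2H (10 mol %), 50% aq H2O2 (1.5 equiv), 1,4-dioxane, 35 °C, 36 h; extractive work-up, crude 5 then SmI2 (2.5 equiv), THF/MeOH, −90 °C; silica chromatography
Reagents that add atoms: hydrogen peroxide, OO
Why: Proposed new method: catalyst-controlled aminocatalytic Weitz–Scheffer epoxidation of a racemic γ-stereogenic β,β-disubstituted cyclohexenone, used as a divergent resolution and telescoped with SmI2 Cα–O scission (net conjugate hydration): the primary amine condenses with the single carbonyl (C3) to an iminium ion, the protonated quinuclidine hydrogen-bonds H2O2 and delivers it to one face of C5 whatever the configuration at C6 (the two ring faces are intrinsically similar, one shielded by the C6 side chain and the other by the axial C1 methyl), and enamine closure onto O–O gives the cis-fused oxirane that fixes the C5–O bond as 5S; (6S)-4 therefore gives 5 and, after SmI2 cleaves only the C4–O bond, 6, whereas (6R)-4 gives the syn diastereomer removed on silica, so this step sets C5 by catalyst control and selects C6 = S; closest known reactions are the cinchona primary amine salt catalysed asymmetric epoxidation of simple cyclic enones and the SmI2 reduction of α,β-epoxy ketones to β-hydroxy ketones.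

Step 4
Reactants: 4 racemic enone
Product: 8 syn-hydroxy ketone, (3R,4S)-3-hydroxy-4-[(1E,3RS)-3-hydroxy-3-methylpenta-1,4-dien-1-yl]-3,5,5-trimethylcyclohexan-1-one (carotenoid 5R,6S; ring OH syn to the side chain), via syn-epoxy ketone 7 (not isolated)
Conditions: 9-amino(9-deoxy)epi-quinine·2CF3CO2H (10 mol %), 50% aq H2O2 (1.5 equiv), 1,4-dioxane, 35 °C, 48 h; extractive work-up, crude 7 then SmI2 (2.5 equiv), THF/MeOH, −90 °C; silica chromatography
Reagents that add atoms: hydrogen peroxide, OO
Why: Proposed new method: the same iminium-directed Weitz–Scheffer epoxidation and SmI2 Cα–O scission as in step 3, run with the pseudo-enantiomeric amine, which delivers H2O2 to the opposite C5 face (5R); (6S)-4 then gives 7 with oxygen syn to the side chain and from it 8, while (6R)-4 gives the anti diastereomer removed on silica, so C5 = R is set by the catalyst and C6 = S by selection; closest known reactions as in step 3.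

Step 5
Reactants: 6 anti-hydroxy ketone
Product: 9 anti-series phosphonium salt, {(2E,4E)-5-[(1S,2S)-2-hydroxy-2,6,6-trimethyl-4-oxocyclohexyl]-3-methylpenta-2,4-dien-1-yl}triphenylphosphonium bromide
Conditions: PPh3·HBr (1.05 equiv), MeOH, 0 °C to 20 °C, 3 h; crystallisation from EtOAc
Reagents that add atoms: triphenylphosphine hydrobromide, Br.c1ccc(cc1)P(c1ccccc1)c1ccccc1
Why: Acid-mediated SN1' phosphonium salt formation: the bis-allylic tertiary carbinol ionises to a pentadienyl cation that PPh3 captures at the terminal carbon to give the conjugated E,E-dienyl salt (both carbinol epimers converge), while the ring carbinol, deactivated by the β-carbonyl, is not ionised at this temperature and no stereocentre is touched.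

Step 6
Reactants: 8 syn-hydroxy ketone
Product: 10 syn-series phosphonium salt, {(2E,4E)-5-[(1S,2R)-2-hydroxy-2,6,6-trimethyl-4-oxocyclohexyl]-3-methylpenta-2,4-dien-1-yl}triphenylphosphonium bromide
Conditions: PPh3·HBr (1.05 equiv), MeOH, 0 °C to 20 °C, 3 h; crystallisation from EtOAc
Reagents that add atoms: triphenylphosphine hydrobromide, Br.c1ccc(cc1)P(c1ccccc1)c1ccccc1
Why: The same SN1' phosphonium salt formation as in step 5, here kept at high PPh3 concentration so that intermolecular capture of the pentadienyl cation outruns attack by the syn ring hydroxyl.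

Step 7
Reactants: 9 anti-series phosphonium salt; 11 (2E,4E,6E)-2,7-dimethylocta-2,4,6-trienedial (3 equiv)
Product: 13 C25 apo-aldehyde, (2E,4E,6E,8E,10E,12E)-13-[(1S,2S)-2-hydroxy-2,6,6-trimethyl-4-oxocyclohexyl]-2,7,11-trimethyltrideca-2,4,6,8,10,12-hexaenal, via anti-series ylide 12 (not isolated)
Conditions: 1,2-epoxybutane (10 equiv), EtOH, 70 °C, argon, dark; then heptane, 90 °C (Z to E); excess 11 recovered
Reagents that add atoms: none
Why: Wittig olefination of the semi-stabilised allylic ylide, generated without free base by bromide opening of the epoxide, with one formyl group of the excess dialdehyde; the neutral medium spares the β-hydroxy ketone from E1cB loss of water and retro-aldol cleavage, and the new C11=C12 bond is equilibrated thermally to E.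

Step 8
Reactants: 13 C25 apo-aldehyde; 10 syn-series phosphonium salt
Product: 15 target, (5S,6S,5'R,6'S)-5,5'-dihydroxy-5,6,5',6'-tetrahydro-β,β-carotene-3,3'-dione, via syn-series ylide 14 (not isolated)
Conditions: 1,2-epoxybutane (10 equiv), EtOH/CH2Cl2, 60 °C, argon, dark; then EtOAc/heptane, 80 °C (Z to E); crystallisation
Reagents that add atoms: none
Why: A second base-free Wittig olefination joins the syn end group to the polyene aldehyde at C11'=C12', and thermal isomerisation followed by crystallisation gives the all-E nonaene without touching the four ring stereocentres.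

## Compound list

1 | (±)-α-ionone, (3E)-4-(2,6,6-trimethylcyclohex-2-en-1-yl)but-3-en-2-one | CC(=O)/C=C/C1C(C)=CCCC1(C)C | starting material
2 | vinylmagnesium bromide | C=C[Mg]Br | starting material
3 | vinyl-α-ionol, (1E,3RS)-3-methyl-1-[(1RS)-2,6,6-trimethylcyclohex-2-en-1-yl]penta-1,4-dien-3-ol (racemic, both carbinol epimers) | C=CC(C)(O)/C=C/C1C(C)=CCCC1(C)C | intermediate
4 | racemic enone, (4RS)-4-[(1E,3RS)-3-hydroxy-3-methylpenta-1,4-dien-1-yl]-3,5,5-trimethylcyclohex-2-en-1-one | C=CC(C)(O)/C=C/C1C(C)=CC(=O)CC1(C)C | intermediate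
5 | anti-epoxy ketone, (1R,5S,6R)-5-[(1E,3RS)-3-hydroxy-3-methylpenta-1,4-dien-1-yl]-4,4,6-trimethyl-7-oxabicyclo[4.1.0]heptan-2-one (oxirane oxygen anti to the side chain) | C=CC(C)(O)/C=C/[C@H]1C(C)(C)CC(=O)[C@@H]2O[C@]12C | intermediate
6 | anti-hydroxy ketone, (3S,4S)-3-hydroxy-4-[(1E,3RS)-3-hydroxy-3-methylpenta-1,4-dien-1-yl]-3,5,5-trimethylcyclohexan-1-one | C=CC(C)(O)/C=C/[C@H]1C(C)(C)CC(=O)C[C@]1(C)O | intermediate
7 | syn-epoxy ketone, (1S,5S,6S)-5-[(1E,3RS)-3-hydroxy-3-methylpenta-1,4-dien-1-yl]-4,4,6-trimethyl-7-oxabicyclo[4.1.0]heptan-2-one (oxirane oxygen syn to the side chain) | C=CC(C)(O)/C=C/[C@H]1C(C)(C)CC(=O)[C@H]2O[C@@]12C | intermediate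
8 | syn-hydroxy ketone, (3R,4S)-3-hydroxy-4-[(1E,3RS)-3-hydroxy-3-methylpenta-1,4-dien-1-yl]-3,5,5-trimethylcyclohexan-1-one | C=CC(C)(O)/C=C/[C@H]1C(C)(C)CC(=O)C[C@@]1(C)O | intermediate
9 | anti-series phosphonium salt, {(2E,4E)-5-[(1S,2S)-2-hydroxy-2,6,6-trimethyl-4-oxocyclohexyl]-3-methylpenta-2,4-dien-1-yl}triphenylphosphonium bromide | CC(/C=C/[C@H]1C(C)(C)CC(=O)C[C@]1(C)O)=C\C[P+](c1ccccc1)(c1ccccc1)c1ccccc1.[Br-] | intermediate
10 | syn-series phosphonium salt, {(2E,4E)-5-[(1S,2R)-2-hydroxy-2,6,6-trimethyl-4-oxocyclohexyl]-3-methylpenta-2,4-dien-1-yl}triphenylphosphonium bromide | CC(/C=C/[C@H]1C(C)(C)CC(=O)C[C@@]1(C)O)=C\C[P+](c1ccccc1)(c1ccccc1)c1ccccc1.[Br-] | intermediate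
11 | (2E,4E,6E)-2,7-dimethylocta-2,4,6-trienedial (C10 dialdehyde) | O=C/C(C)=C/C=C/C=C(C)/C=O | starting material
12 | anti-series ylide, triphenylphosphonium ylide of 9 | CC(/C=C/[C@H]1C(C)(C)CC(=O)C[C@]1(C)O)=C\[CH-][P+](c1ccccc1)(c1ccccc1)c1ccccc1 | intermediate
13 | C25 apo-aldehyde, (2E,4E,6E,8E,10E,12E)-13-[(1S,2S)-2-hydroxy-2,6,6-trimethyl-4-oxocyclohexyl]-2,7,11-trimethyltrideca-2,4,6,8,10,12-hexaenal | CC(/C=C/C=C(C)/C=C/[C@H]1C(C)(C)CC(=O)C[C@]1(C)O)=C\C=C\C=C(C)\C=O | intermediate
14 | syn-series ylide, triphenylphosphonium ylide of 10 | CC(/C=C/[C@H]1C(C)(C)CC(=O)C[C@@]1(C)O)=C\[CH-][P+](c1ccccc1)(c1ccccc1)c1ccccc1 | intermediate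
15 | (5S,6S,5'R,6'S)-5,5'-dihydroxy-5,6,5',6'-tetrahydro-β,β-carotene-3,3'-dione, all-E | CC(/C=C/C=C(C)/C=C/[C@H]1C(C)(C)CC(=O)C[C@]1(C)O)=C\C=C\C=C(C)\C=C\C=C(C)\C=C\[C@H]1C(C)(C)CC(=O)C[C@@]1(C)O | target

## Step count and risks

Total step count: 8 (steps 3/4 and 5/6 are parallel pairs). Longest linear sequence: 6 (steps 1, 2, 3, 5, 7, 8).

Steps most likely to fail:

Step 4 (new method, oxygen entering syn to the C6 side chain). If the substrate bias of (6S)-4 is stronger than the catalyst, 8 forms slowly or is replaced by 6, and its optical purity rests on the catalyst's face selectivity. The enantiomeric excess is checked on 8 and upgraded by crystallising 10. The fallback uses known chemistry, sets out from 4 and comes back at 8. Enantioselective conjugate borylation of β,β-disubstituted cyclohexenones is established: CuCl, NaOt-Bu and one enantiomer of QuinoxP* with B2pin2 and MeOH in THF at 0 °C add boron to C5 under ligand control. This gives the syn tertiary pinacol boronate F1, which is separated on silica from the boronate of the 6R half. Stereoretentive oxidation of the C–B bond with NaBO3·4H2O in THF/water then gives 8.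

Step 3 (same new method, oxygen anti to the side chain). Its risks are low conversion of the hindered isophorone-type iminium ion and erosion of the enantiomeric excess of 6 by anti product formed from (6R)-4 through the disfavoured face. The run is stopped short of full conversion if needed, and 9 is recrystallised. The fallback uses known chemistry, sets out from 4 and comes back at 6. The same copper-catalysed conjugate borylation with the other enantiomer of QuinoxP* gives the anti tertiary pinacol boronate F2. NaBO3·4H2O oxidation with retention then gives 6.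

Step 2 (allylic oxidation beside a free bis-allylic tertiary alcohol). Abstraction of the doubly allylic C6–H or fragmentation of the alkoxyl radical may compete with oxidation at C3. The fallback sets out from 1 and comes back at 4, changing the order of events. The oxidation is done first on α-ionone, where it is well precedented (t-BuOOH, NaOCl, MeCN, 0 °C), to give 3-oxo-α-ionone F3. Vinylmagnesium bromide with CeCl3 in THF at −78 °C is then added to the less hindered acyclic enone carbonyl, and the regioisomeric ring adduct is removed on silica.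

## Further compounds

F1 | step 4 | syn tertiary pinacol boronate, (4R,5S)-4-[(1E,3RS)-3-hydroxy-3-methylpenta-1,4-dien-1-yl]-3,3,5-trimethyl-5-(4,4,5,5-tetramethyl-1,3,2-dioxaborolan-2-yl)cyclohexan-1-one (boron in the place of the ring hydroxyl of 8) | C=CC(C)(O)/C=C/[C@H]1C(C)(C)CC(=O)C[C@@]1(C)B1OC(C)(C)C(C)(C)O1
F2 | step 3 | anti tertiary pinacol boronate, (4R,5R)-4-[(1E,3RS)-3-hydroxy-3-methylpenta-1,4-dien-1-yl]-3,3,5-trimethyl-5-(4,4,5,5-tetramethyl-1,3,2-dioxaborolan-2-yl)cyclohexan-1-one (boron in the place of the ring hydroxyl of 6) | C=CC(C)(O)/C=C/[C@H]1C(C)(C)CC(=O)C[C@]1(C)B1OC(C)(C)C(C)(C)O1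
F3 | step 2 | (±)-3-oxo-α-ionone, 3,5,5-trimethyl-4-[(1E)-3-oxobut-1-en-1-yl]cyclohex-2-en-1-one | CC(=O)/C=C/C1C(C)=CC(=O)CC1(C)C
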